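If X is what a repeat of these flasks is to yield, the reading to watch is the sum of X and E, and not E by itself.

| setting | violet | red | blue | Monday's | Sunday's | Thursday's | Tuesday's |
|---|---|---|---|---|---|---|---|
| E | 0.70 M | 1.1 M | 0.50 M | 0.50 M | 0.50 M | 0.50 M | 0.50 M |
| J | 0.50 mM | 0.50 mM | 0.75 mM | 0.50 mM | 0.50 mM | 0.50 mM | 0.50 mM |
| temperature | 35 °C | 65 °C | 35 °C |  | 90 °C | 65 °C | 40 °C |
| remark | run made earlier | run made earlier | run made earlier | at 40 °C until 12 h, from then on at 90 °C |  |  |  |
| time |  |  |  | 40 h | 40 h | 40 h | 40 h |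

| run | time / h | X / % | E / % |
|---|---|---|---|
| violet | 50.0 | 16 | 85 |
| violet | 120 | 30 | 71 |
| violet | 240 | 52 | 51 |
| violet | 360 | 64 | 35 |
| violet | 480 | 76 | 22 |
| red | 20.0 | 53 | 50 |
| red | 40.0 | 79 | 21 |
| red | 72.0 | 90 | 8 |
| red | 96.0 | 93 | 3 |
| blue | 40.0 | 11 | 84 |
| blue | 72.0 | 22 | 75 |
| blue | 144 | 40 | 54 |
| blue | 240 | 64 | 44 |
| blue | 480 | 82 | 15 |

(standard deviation of a reading: 2 percentage points)

- the flask that comes out highest in amount of X, in percent of the E charged, or "all alike" when all lie within 1.5 percentage points (Monday's / Sunday's / Thursday's / Tuesday's / all alike)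
- X at the end, in percent of the E charged, Monday's
- X at the end, in percent of the E charged, Sunday's
- X at the end, in percent of the E charged, Thursday's
- X at the end, in percent of the E charged, Tuesday's

- a reading or a percentage of X counts all its forms, free or not

Take the main step first, E going to X in first order with a constant k_E. The slope of ln E gives 0.0352 h⁻¹ in the red run at 65 °C and 0.00314 h⁻¹ in the violet run at 35 °C. Spacing k_E geometrically with temperature gives 0.264 h⁻¹ at 90 °C and 0.00470 h⁻¹ at 40 °C. On this step by itself, Tuesday's reaches 17.1% and Thursday's 75.6%, while Sunday's keeps 0.00258% of its E.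

Now add a loss of X with a constant k_L. In the red run the sum X + E falls from 100% at 40.0 h to 96.0% at 96.0 h, a weak reading, since each of the four values carries 2 percentage points. Divided by the time and by X near 90%, it gives k_L = 7.94 × 10⁻⁴ h⁻¹. The quantity to carry is the loss ratio ρ = k_L/k_E, here 0.0225, the selectivity factor of the two consecutive steps. With both steps first order, X stops rising at the crossing where E/X has fallen to ρ. Thursday's, with E/X near 0.323 at its end, is still on the rising side.

Last comes the heat, whose effect on ρ no run shows. With ρ held constant, the hot flasks lie past the crossing and decay at ρ·k_E: Sunday's ends near 78.8% and Monday's, after 28.0 h hot, near 84.7%, the higher of the flasks. Monday's drops below Thursday's once ρ at 90 °C passes 0.0379.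

The forecast gives Monday's 94%, Sunday's 93%, Thursday's 76% and Tuesday's 17%, and says of Monday's: “Equal or slightly higher”. It parts from this reckoning on Sunday's, standing above 78.8%.

Thursday's comes out highest at 75.0%, with Monday's at 70.7%, Sunday's at 58.7% and Tuesday's at 17.2%. In Sunday's, Q holds 41.3% at 40.0 h.

    X → Q (k = 3.20 × 10⁻⁴ min⁻¹, Ea = 122 kJ mol⁻¹)
    E + D → L + X (k = 1.10 × 10⁶ M⁻¹ s⁻¹, Ea = 21.0 kJ mol⁻¹)
    2 L → G (k = 3.30 × 10⁸ M⁻¹ s⁻¹, Ea = 8.00 kJ mol⁻¹)
    E + L → X + L, rate k4*[L]*[E] (k = 61000 M⁻¹ s⁻¹, Ea = 11.0 kJ mol⁻¹)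
    J → 2 D (k = 3.70 × 10⁻⁵ min⁻¹, Ea = 130 kJ mol⁻¹)
    Z ⇌ X, rate k6*(cs6 - [X]) while solid is left; crystals form when [X] > cs6 (solubility = 0.280 M, k = 0.00960 min⁻¹)
    (constants at 90 °C)

Between 20.0 h and 40.0 h, Sunday's sum X + E falls at 0.0152 h⁻¹ and its E at 0.209 h⁻¹, so ρ in Sunday's reads 0.0726, which is 3.23 times the 65 °C reading, and the loss constant stands above the 0.0100 h⁻¹ at which Monday's drops below Thursday's. Carried to Monday's, this loss constant takes the sum of 92.6% at 20.0 h to 68.3% at 40.0 h, and Monday's X stands at 70.7%.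

The readings are calculated with made-up constants, noise included.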